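Late in Thursday's and Saturday's runs Q is down to 1.2% and 0%, while Z stands at 91.1% and 91.2%. From that end I build up the new flask of 0.15 M of D.

| flask | D | remark | time |
|---|---|---|---|
| Thursday's | 0.075 M | run made earlier |  |
| Saturday's | 0.11 M | run made earlier |  |
| flask | 0.15 M |  | 1.5 h |

| run | time / min | Q / % | Z / % |
|---|---|---|---|
| Thursday's | 0.833 | 61.8 | 4.7 |
| Thursday's | 4.00 | 47.1 | 46.7 |
| Thursday's | 20.0 | 3.6 | 89.6 |
| Thursday's | 90.0 | 1.2 | 91.1 |
| Saturday's | 0.833 | 59.0 | 5.8 |
| Saturday's | 4.00 | 47.2 | 47.0 |
| Saturday's | 20.0 | 2.4 | 89.9 |
| Saturday's | 90.0 | 0 | 91.2 |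

(readings scatter by 1 percentage point)

1. when, up to 1.5 h, the flask holds most Q, in min
2. the amount of Q, in percent of the D charged, at that time
3. earliest time at which at least nineteen twentieths of that best amount are there, in min
4. latest time at which they still are, in min

- what is said of Z includes J
- J is a solid; its amount is given per volume of the solution
- steps thought possible: D -> E; E -> Q; Q -> Z; E -> X; J <-> Z

With D going straight to Q and nothing else, Q's top would be the whole charge, 100 percent. Now I add the side step E to X. Q and Z together end near 91.8% in the two runs, so that is the roof for Q, and the rest I book as X.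

Next comes Q's loss to Z. Saturday's charge is 1.47 times Thursday's, yet at 4.00 min Q reads 47.1% and 47.2%. So I take the rate of that loss as proportional to c_Q, that is, first order. The fall from 4.00 min to 20.0 min, pooled over both runs, gives 0.172 /min as Q's loss constant, the share of the Q present that leaves per minute.

Last comes the making of Q. At 0.833 min Q and Z together stand at about 65.6%. Treated as one step, that gives a making constant of 1.51 /min, which is 8.78 times the loss constant. Q tops where making equals loss, at 1.62 min. The top is then the roof thinned by the loss constant over that time, so I expect 69.4%.

The forecast, which like me chose to “treat all steps as first order”, says 71% at 1.55 min, with a window from 1.1 min to 2.25 min.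

The flask gives 69.2% at 1.47 min, with a window from 1.03 min to 2.10 min.

    D → E (k = 0.0300 /s)
    E → Q (k = 0.140 /s)
    Q → Z (k = 0.00350 /s)
    E → X (k = 0.0120 /s)
    J ⇌ Z, rate k5*(cs5 - [Z]) while solid is left; crystals form when [Z] > cs5 (solubility = 0.110 M, k = 0.410 /s)

At that time the flask holds 0% of J, against 18.8% at 1.50 h, and the saturation of Z changes the highest Q by nothing. The roof thinned by 0.172 /min over the flask's own 1.47 min gives 71.3%. My reckoning has no concentration in it, so for a neighbour flask charged with 0.060 M of D it gives 69.4% again, and that neighbour's highest Q is 69.2%.

Readings and results were generated by integration for an exercise.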